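**Plan**

- Retrosynthesis: the last bond cut is the one between the spiro carbon and one CH= of the dienone ring (ring B). Then follow the C=C of the opened dienone, the one-carbon link at the benzylic ring carbon, the aryl–carbonyl bond of the seven-membered ring (back to a 6-aryl δ-lactone with an ortho bromide), the C–CH3 bond at C-4 of that lactone, the lactone C=C, and the carbinol C–C bond.
- Forward: aryl aldehyde → syn homoallylic alcohol → δ-lactone (temporary ring) → seven-membered aryl ketone by an anionic O→C acyl shift → one-carbon homologation → open-chain cross-conjugated dienone → closure of ring B, which gives the target directly.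
- Stereochemistry: the benzylic C–O centre and the adjacent C–CH3 centre come from a reagent-controlled (Z)-crotylboration. The second C–CH3 centre comes from substrate-controlled cuprate addition to the lactone. All three are carried unchanged.
- Enabling feature: the spiro carbon is both benzylic to ring A and γ to the dienone C=O through a CH=C(OCH3) unit. The two CH=C(OCH3) arms of ring B are constitutionally identical, so the spiro carbon is not a stereocentre. An open precursor can therefore be closed at this carbon by γ-deprotonation, 6π ring closure and loss of methoxide, with no stereocontrol needed at the new quaternary centre.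

Key step: step 11

Assumption: diethyl (methoxymethyl)phosphonate and (+)-B-methoxydiisopinocampheylborane are taken as commercial; the enol-ether and side-chain double-bond geometries and the formyl-bearing carbon are left unassigned because the key step erases them.

**Step 1**
Reactants: 1 2-bromo-3,4,5-trimethoxybenzaldehyde
Product: 3 (1R,2S)-1-(2-bromo-3,4,5-trimethoxyphenyl)-2-methylbut-3-en-1-ol, via borinate ester 2 (not isolated)
Conditions: cis-2-butene, KOtBu, nBuLi, THF, −78 → −45 °C; (+)-Ipc2BOMe [from (−)-α-pinene], −78 °C; BF3·OEt2; then 1, −78 °C; then 3 M NaOH, 30% H2O2, rt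
Reagents that add atoms: B-[(Z)-but-2-en-1-yl]diisopinocampheylborane (made in the flask), C/C=C\CB([C@H]1C[C@H]2C[C@@H]([C@@H]1C)C2(C)C)[C@H]1C[C@H]2C[C@@H]([C@@H]1C)C2(C)C
Why: Brown crotylboration through a closed chair-like six-membered transition state; the (Z)-crotyl geometry should give the syn 1,2-relationship, and the isopinocampheyl groups from (−)-α-pinene should direct attack to the Re face of the aldehyde, setting C-1 (R) and C-2 (S).

**Step 2**
Reactants: 3 (1R,2S)-1-(2-bromo-3,4,5-trimethoxyphenyl)-2-methylbut-3-en-1-ol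
Product: 4 (1R,2S)-1-(2-bromo-3,4,5-trimethoxyphenyl)-2-methylbut-3-en-1-yl prop-2-enoate
Conditions: CH2=CHCOCl, Et3N, DMAP (cat.), CH2Cl2, 0 °C → rt
Reagents that add atoms: acryloyl chloride, C=CC(=O)Cl
Why: standard acylation of a secondary benzylic alcohol under nucleophilic catalysis; no stereocentre is touched.

**Step 3**
Reactants: 4 (1R,2S)-1-(2-bromo-3,4,5-trimethoxyphenyl)-2-methylbut-3-en-1-yl prop-2-enoate
Product: 5 (5S,6R)-6-(2-bromo-3,4,5-trimethoxyphenyl)-5-methyl-5,6-dihydro-2H-pyran-2-one
Conditions: second-generation Grubbs catalyst RuCl2(=CHPh)(PCy3)(H2IMes) (5 mol%), CH2Cl2 (5 mM), 40 °C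
Reagents that add atoms: none
Why: ring-closing olefin metathesis of an acrylate with a monosubstituted alkene to an α,β-unsaturated δ-lactone, driven by loss of ethylene; the aryl bromide and both stereocentres are inert.

**Step 4**
Reactants: 5 (5S,6R)-6-(2-bromo-3,4,5-trimethoxyphenyl)-5-methyl-5,6-dihydro-2H-pyran-2-one
Product: 6 (4R,5S,6R)-6-(2-bromo-3,4,5-trimethoxyphenyl)-4,5-dimethyloxan-2-one
Conditions: Me2CuLi (from MeLi and CuI), Et2O, −78 → −30 °C; aq. NH4Cl
Reagents that add atoms: lithium dimethylcuprate, C[Cu-]C.[Li+]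
Why: conjugate addition of a Gilman cuprate to the dihydropyranone, expected on the face opposite the pseudoaxial C-5 methyl (and opposite the cis C-6 aryl) of the half-chair, which sets the new centre trans to the existing methyl; the aryl bromide should not react with Me2CuLi at this temperature.

**Step 5**
Reactants: 6 (4R,5S,6R)-6-(2-bromo-3,4,5-trimethoxyphenyl)-4,5-dimethyloxan-2-one
Product: 9 (5R,6S,7R)-1,2,3-trimethoxy-6,7-dimethyl-9-oxo-6,7,8,9-tetrahydro-5H-benzo[7]annulen-5-yl benzoate, via aryllithium 7 (not isolated), via lithium alkoxide 8 (not isolated)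
Conditions: tBuLi (2.0 eq), THF, −95 → −40 °C; then PhCOCl, DMAP (cat.), −40 °C → rt
Reagents that add atoms: benzoyl chloride, O=C(Cl)c1ccccc1
Why: Parham-type Br/Li exchange gives 7, whose attack on the lactone carbonyl through a five-membered transition state and collapse of the tetrahedral adduct amount to an anionic homo-Fries 1,4-O→C acyl shift; this turns the six-membered lactone into the seven-membered aryl ketone and frees the benzylic alkoxide 8 for benzoylation, and no bond to a stereocentre is broken.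

**Step 6**
Reactants: 9 (5R,6S,7R)-1,2,3-trimethoxy-6,7-dimethyl-9-oxo-6,7,8,9-tetrahydro-5H-benzo[7]annulen-5-yl benzoate
Product: 10 (5R,6S,7R)-1,2,3-trimethoxy-9-(methoxymethylidene)-6,7-dimethyl-6,7,8,9-tetrahydro-5H-benzo[7]annulen-5-yl benzoate
Conditions: Ph3P(CH2OMe)Cl, NaN(SiMe3)2, THF, 0 °C; then 9, 0 °C → rt
Reagents that add atoms: (methoxymethylidene)triphenylphosphorane (made in the flask), COC=P(c1ccccc1)(c1ccccc1)c1ccccc1
Why: Wittig methoxymethylenation of the aryl ketone (one-carbon homologation at the carbonyl carbon); the non-nucleophilic amide base and low temperature are chosen so that the benzoate should survive, and the alkene geometry is of no consequence.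

**Step 7**
Reactants: 10 (5R,6S,7R)-1,2,3-trimethoxy-9-(methoxymethylidene)-6,7-dimethyl-6,7,8,9-tetrahydro-5H-benzo[7]annulen-5-yl benzoate
Product: 11 (5R,6S,7R,9RS)-9-formyl-1,2,3-trimethoxy-6,7-dimethyl-6,7,8,9-tetrahydro-5H-benzo[7]annulen-5-yl benzoate
Conditions: 1 M aq. HCl, THF, rt; used without storage
Reagents that add atoms: water, O
Why: acid-catalysed enol ether hydrolysis (protonation at the benzylic carbon, capture of the oxocarbenium ion by water) should give the α-aryl aldehyde; the new benzylic centre forms as a mixture that is erased in step 11.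

**Step 8**
Reactants: 12 methyl methoxyacetate
Product: 14 methyl 2,3-dimethoxyprop-2-enoate, via sodium enolate 13 (not isolated)
Conditions: HCO2Me, NaH, THF, 0 °C → rt; then Me2SO4, DMF, rt
Reagents that add atoms: methyl formate, COC=O; dimethyl sulfate, COS(=O)(=O)OC
Why: crossed Claisen formylation of the ester enolate followed by O-methylation of the resulting sodium enolate, the standard route to β-methoxyacrylates; the double-bond geometry is of no consequence.

**Step 9**
Reactants: 15 diethyl (methoxymethyl)phosphonate; 14 methyl 2,3-dimethoxyprop-2-enoate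
Product: 16 diethyl (1,3,4-trimethoxy-2-oxobut-3-en-1-yl)phosphonate
Conditions: 15 (2.1 eq), LiN(iPr)2 (2.1 eq), THF, −78 °C; then 14 (1 eq), −78 → −30 °C; AcOH
Reagents that add atoms: none
Why: Claisen-type C-acylation of the lithiated α-methoxy phosphonate by the ester (standard β-ketophosphonate synthesis, the second equivalent of carbanion being consumed by the acidic product); the hard lithium carbanion should attack the ester carbonyl and not the doubly donor-substituted β-carbon.

**Step 10**
Reactants: 11 (5R,6S,7R,9RS)-9-formyl-1,2,3-trimethoxy-6,7-dimethyl-6,7,8,9-tetrahydro-5H-benzo[7]annulen-5-yl benzoate; 16 diethyl (1,3,4-trimethoxy-2-oxobut-3-en-1-yl)phosphonate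
Product: 17 (5R,6S,7R,9RS)-1,2,3-trimethoxy-6,7-dimethyl-9-(2,4,5-trimethoxy-3-oxopenta-1,4-dien-1-yl)-6,7,8,9-tetrahydro-5H-benzo[7]annulen-5-yl benzoate
Conditions: 16, NaH, THF, 0 °C; then 11, 0 °C → rt; chromatography on Et3N-washed silica
Reagents that add atoms: none
Why: Horner–Wadsworth–Emmons olefination; the weakly basic stabilised phosphonate anion should add to the enolisable α-aryl aldehyde faster than it deprotonates it, and neither the geometry of the new C=C nor the configuration of the adjacent carbon matters because step 11 erases both.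

**Step 11**
Reactants: 17 (5R,6S,7R,9RS)-1,2,3-trimethoxy-6,7-dimethyl-9-(2,4,5-trimethoxy-3-oxopenta-1,4-dien-1-yl)-6,7,8,9-tetrahydro-5H-benzo[7]annulen-5-yl benzoate
Product: 20 (5R,6S,7R)-1,2,3,3',5'-pentamethoxy-6,7-dimethyl-4'-oxo-5,6,7,8-tetrahydrospiro[benzo[7]annulene-9,1'-cyclohexa[2,5]dien]-5-yl benzoate, via potassium trienolate 18 (not isolated), via potassium spiro enolate 19 (not isolated)
Conditions: KN(SiMe3)2 (1.1 eq), THF, −78 → −20 °C; AcOH, −20 °C
Reagents that add atoms: none
Why: Proposed new method: the only acidic C–H of 17 is the tertiary benzylic hydrogen on the ring carbon γ to the ketone (both α-carbons are methoxy-bearing vinyl carbons), so KN(SiMe3)2 should give the cross-conjugated trienolate 18, in which the exocyclic benzylic carbon and the terminal CH(OCH3) carbon are the two ends of a 3-oxidohexatriene. Thermal disrotatory 6π-electrocyclisation (in polar terms a 6-endo-trig vinylogous Michael addition of the benzylic carbanion to the β-methoxy enone) should close the six-membered ring to enolate 19, and E1cB loss of methoxide then restores the second C=C(OCH3) and makes the closure irreversible. The closest known reaction types are the anion-accelerated electrocyclisation of oxido-substituted hexatrienes and the aminotriene cyclisation–elimination of vinamidinium benzannulations; here the fully substituted terminus stops the sequence at the cross-conjugated dienone instead of an arene. No new stereocentre results, because the two arms of the new ring are constitutionally identical and the transient centres of 19 vanish on elimination, while the three ring stereocentres lie outside the reacting π-system and carry no acidic hydrogen. The step needs the U-shaped enolate in which the oxido oxygen is syn to both flanking methoxy groups, which chelation of K+ by these three oxygens should favour. It must also be run under base only, since acid would divert the α-alkoxy divinyl ketone into a Nazarov closure, and the cold quench is meant to keep the liberated methoxide from attacking the benzoate.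

**Compound list**

1 | 2-bromo-3,4,5-trimethoxybenzaldehyde | COc1cc(C=O)c(Br)c(OC)c1OC | starting material
2 | (1R,2S)-1-(2-bromo-3,4,5-trimethoxyphenyl)-2-methylbut-3-en-1-yl diisopinocampheylborinate | C=C[C@H](C)[C@@H](OB([C@H]1C[C@H]2C[C@@H]([C@@H]1C)C2(C)C)[C@H]1C[C@H]2C[C@@H]([C@@H]1C)C2(C)C)c1cc(OC)c(OC)c(OC)c1Br | intermediate
3 | (1R,2S)-1-(2-bromo-3,4,5-trimethoxyphenyl)-2-methylbut-3-en-1-ol | C=C[C@H](C)[C@@H](O)c1cc(OC)c(OC)c(OC)c1Br | intermediate
4 | (1R,2S)-1-(2-bromo-3,4,5-trimethoxyphenyl)-2-methylbut-3-en-1-yl prop-2-enoate | C=C[C@H](C)[C@@H](OC(=O)C=C)c1cc(OC)c(OC)c(OC)c1Br | intermediate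
5 | (5S,6R)-6-(2-bromo-3,4,5-trimethoxyphenyl)-5-methyl-5,6-dihydro-2H-pyran-2-one | O=C1C=C[C@H](C)[C@@H](O1)c1cc(OC)c(OC)c(OC)c1Br | intermediate
6 | (4R,5S,6R)-6-(2-bromo-3,4,5-trimethoxyphenyl)-4,5-dimethyloxan-2-one (4,5-trans, 5,6-cis) | O=C1C[C@@H](C)[C@H](C)[C@@H](O1)c1cc(OC)c(OC)c(OC)c1Br | intermediate
7 | {6-[(2R,3S,4R)-3,4-dimethyl-6-oxooxan-2-yl]-2,3,4-trimethoxyphenyl}lithium | O=C1C[C@@H](C)[C@H](C)[C@@H](O1)c1cc(OC)c(OC)c(OC)c1[Li] | intermediate
8 | lithium (5R,6S,7R)-1,2,3-trimethoxy-6,7-dimethyl-9-oxo-6,7,8,9-tetrahydro-5H-benzo[7]annulen-5-olate | O=C1C[C@@H](C)[C@H](C)[C@@H]([O-])c2cc(OC)c(OC)c(OC)c12.[Li+] | intermediate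
9 | (5R,6S,7R)-1,2,3-trimethoxy-6,7-dimethyl-9-oxo-6,7,8,9-tetrahydro-5H-benzo[7]annulen-5-yl benzoate | O=C1C[C@@H](C)[C@H](C)[C@@H](OC(=O)c2ccccc2)c2cc(OC)c(OC)c(OC)c12 | intermediate
10 | (5R,6S,7R)-1,2,3-trimethoxy-9-(methoxymethylidene)-6,7-dimethyl-6,7,8,9-tetrahydro-5H-benzo[7]annulen-5-yl benzoate (E/Z mixture) | COC=C1C[C@@H](C)[C@H](C)[C@@H](OC(=O)c2ccccc2)c2cc(OC)c(OC)c(OC)c12 | intermediate
11 | (5R,6S,7R,9RS)-9-formyl-1,2,3-trimethoxy-6,7-dimethyl-6,7,8,9-tetrahydro-5H-benzo[7]annulen-5-yl benzoate | O=CC1C[C@@H](C)[C@H](C)[C@@H](OC(=O)c2ccccc2)c2cc(OC)c(OC)c(OC)c12 | intermediate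
12 | methyl methoxyacetate | COCC(=O)OC | starting material
13 | sodium 2,3-dimethoxy-3-oxoprop-1-en-1-olate | COC(=O)C(OC)=C[O-].[Na+] | intermediate
14 | methyl 2,3-dimethoxyprop-2-enoate (E/Z mixture) | COC=C(OC)C(=O)OC | intermediate
15 | diethyl (methoxymethyl)phosphonate | CCOP(=O)(COC)OCC | starting material
16 | diethyl (1,3,4-trimethoxy-2-oxobut-3-en-1-yl)phosphonate | CCOP(=O)(OCC)C(OC)C(=O)C(OC)=COC | intermediate
17 | (5R,6S,7R,9RS)-1,2,3-trimethoxy-6,7-dimethyl-9-(2,4,5-trimethoxy-3-oxopenta-1,4-dien-1-yl)-6,7,8,9-tetrahydro-5H-benzo[7]annulen-5-yl benzoate (double-bond isomers) | COC=C(OC)C(=O)C(OC)=CC1C[C@@H](C)[C@H](C)[C@@H](OC(=O)c2ccccc2)c2cc(OC)c(OC)c(OC)c12 | intermediate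
18 | potassium 1-[(5R,6S,7R)-5-(benzoyloxy)-1,2,3-trimethoxy-6,7-dimethyl-5,6,7,8-tetrahydro-9H-benzo[7]annulen-9-ylidene]-2,4,5-trimethoxypenta-2,4-dien-3-olate | COC=C(OC)C([O-])=C(OC)C=C1C[C@@H](C)[C@H](C)[C@@H](OC(=O)c2ccccc2)c2cc(OC)c(OC)c(OC)c12.[K+] | intermediate
19 | potassium (5R,6S,7R)-5-(benzoyloxy)-1,2,2',3,3',5'-hexamethoxy-6,7-dimethyl-5,6,7,8-tetrahydrospiro[benzo[7]annulene-9,1'-cyclohexa[3,5]dien]-4'-olate | COC1C(OC)=C([O-])C(OC)=CC12C[C@@H](C)[C@H](C)[C@@H](OC(=O)c1ccccc1)c1cc(OC)c(OC)c(OC)c12.[K+] | intermediate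
20 | (5R,6S,7R)-1,2,3,3',5'-pentamethoxy-6,7-dimethyl-4'-oxo-5,6,7,8-tetrahydrospiro[benzo[7]annulene-9,1'-cyclohexa[2,5]dien]-5-yl benzoate | COC1=CC2(C=C(OC)C1=O)C[C@@H](C)[C@H](C)[C@@H](OC(=O)c1ccccc1)c1cc(OC)c(OC)c(OC)c12 | target

**Step count and risks**

Total: 11 steps. Longest linear sequence: 9 steps (steps 1–7, 10 and 11 from 1); the phosphonate 16 takes 2 steps (8 and 9).

Steps most likely to fail:

1. Step 11 (Proposed new method). The ring closure may not compete with other paths of the trienolate: an unreactive enolate geometry, acyl transfer from the benzoate to the benzylic carbanion, 1,4-elimination of benzoate through ring A, or cleavage of the benzoate by liberated methoxide. The fallback uses known chemistry (Robinson-type annulation, then dehydrogenation) and sets out from aldehyde 11. Commercial 1,3-dimethoxyacetone, paraformaldehyde and Me2NH·HCl (EtOH, reflux) should give the Mannich base 4-(dimethylamino)-1,3-dimethoxybutan-2-one F1. Heated with 11 and DBU in MeCN, it should lose dimethylamine to 1,3-dimethoxybut-3-en-2-one F2 in the flask. The aldehyde enolate adds to F2 (Michael addition), and the keto aldehyde is then closed by aldol condensation (pyrrolidine, AcOH) to the spiro enone (5R,6S,7R)-1,2,3,3',5'-pentamethoxy-6,7-dimethyl-4'-oxo-5,6,7,8-tetrahydrospiro[benzo[7]annulene-9,1'-cyclohex[2]en]-5-yl benzoate F3. Dehydrogenation of F3 (LiN(SiMe3)2, Me3SiCl; then Pd(OAc)2, O2, DMSO; Saegusa–Ito oxidation) comes back to the route at 20.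

2. Step 5. Proton transfer from the lactone α-CH2 to the aryllithium, attack of tBuLi on the lactone before exchange, or acylation of a bridged hemiketal tautomer of the alkoxide could each erode the acyl shift and trapping. The fallback sets out from lactone 6. AlMe3 and MeNH(OMe)·HCl (CH2Cl2, 0 °C) should open it to (3R,4S,5R)-5-(2-bromo-3,4,5-trimethoxyphenyl)-5-hydroxy-N-methoxy-N,3,4-trimethylpentanamide F4, which is silylated at once (tBuMe2SiOTf, 2,6-lutidine) to the silyl ether F5. tBuLi (2 eq, THF, −90 °C) then closes the seven-membered ring by Parham cyclisation onto the N-methoxy-N-methylamide, whose chelated tetrahedral adduct shields the ketone until work-up, giving (7R,8S,9R)-9-[(tert-butyldimethylsilyl)oxy]-2,3,4-trimethoxy-7,8-dimethyl-6,7,8,9-tetrahydro-5H-benzo[7]annulen-5-one F6. Bu4NF gives (7R,8S,9R)-9-hydroxy-2,3,4-trimethoxy-7,8-dimethyl-6,7,8,9-tetrahydro-5H-benzo[7]annulen-5-one F7, and PhCOCl, pyridine, DMAP comes back to the route at 9.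

3. Step 6. The basic ylide may enolise the hindered ortho-methoxy aryl ketone, and slow olefination would leave time for attack of the ylide on the benzoate. The fallback sets out from ketone 9. Dimethylsulfonium methylide (Me3SI, KN(SiMe3)2, THF, 0 °C; Corey–Chaykovsky epoxidation) should give (5R,6S,7R)-1,2,3-trimethoxy-6,7-dimethyl-5,6,7,8-tetrahydrospiro[benzo[7]annulene-9,2'-oxiran]-5-yl benzoate F8. MgBr2·OEt2 (CH2Cl2, −40 °C; Meinwald rearrangement by benzylic C–O ionisation and 1,2-hydride shift) then comes back to the route at aldehyde 11, by-passing 10.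

**Further compounds**

F1 | step 11 | 4-(dimethylamino)-1,3-dimethoxybutan-2-one | COCC(=O)C(OC)CN(C)C
F2 | step 11 | 1,3-dimethoxybut-3-en-2-one | COCC(=O)C(OC)=C
F3 | step 11 | (5R,6S,7R)-1,2,3,3',5'-pentamethoxy-6,7-dimethyl-4'-oxo-5,6,7,8-tetrahydrospiro[benzo[7]annulene-9,1'-cyclohex[2]en]-5-yl benzoate | COC1CC2(C=C(OC)C1=O)C[C@@H](C)[C@H](C)[C@@H](OC(=O)c1ccccc1)c1cc(OC)c(OC)c(OC)c12
F4 | step 5 | (3R,4S,5R)-5-(2-bromo-3,4,5-trimethoxyphenyl)-5-hydroxy-N-methoxy-N,3,4-trimethylpentanamide | CON(C)C(=O)C[C@@H](C)[C@H](C)[C@@H](O)c1cc(OC)c(OC)c(OC)c1Br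
F5 | step 5 | (3R,4S,5R)-5-(2-bromo-3,4,5-trimethoxyphenyl)-5-[(tert-butyldimethylsilyl)oxy]-N-methoxy-N,3,4-trimethylpentanamide | CON(C)C(=O)C[C@@H](C)[C@H](C)[C@@H](O[Si](C)(C)C(C)(C)C)c1cc(OC)c(OC)c(OC)c1Br
F6 | step 5 | (7R,8S,9R)-9-[(tert-butyldimethylsilyl)oxy]-2,3,4-trimethoxy-7,8-dimethyl-6,7,8,9-tetrahydro-5H-benzo[7]annulen-5-one | O=C1C[C@@H](C)[C@H](C)[C@@H](O[Si](C)(C)C(C)(C)C)c2cc(OC)c(OC)c(OC)c12
F7 | step 5 | (7R,8S,9R)-9-hydroxy-2,3,4-trimethoxy-7,8-dimethyl-6,7,8,9-tetrahydro-5H-benzo[7]annulen-5-one | O=C1C[C@@H](C)[C@H](C)[C@@H](O)c2cc(OC)c(OC)c(OC)c12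
F8 | step 6 | (5R,6S,7R)-1,2,3-trimethoxy-6,7-dimethyl-5,6,7,8-tetrahydrospiro[benzo[7]annulene-9,2'-oxiran]-5-yl benzoate | C1OC12C[C@@H](C)[C@H](C)[C@@H](OC(=O)c1ccccc1)c1cc(OC)c(OC)c(OC)c12
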